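**Plan**
- Retrosynthesis: the tert-butyl mask of the acrylic acid comes off last. Before that, the C2'–O acyl bond of the coumarate ester and the C=C of the C5 acrylate are cut. Then O1–C2 and C1'–C2' are cut together, leaving a phenol with a (Z)-but-2-enyl chain.
- Forward: 4-hydroxybenzaldehyde is O-allylated, rearranged (aryl–C3 bond) and capped to the Z-crotylphenol. One palladium-catalysed operation closes the dihydrofuran ring (the only ring made) and adds the ester carbon. Olefination, ester reduction, acylation and acidolysis complete the chain.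
- Enabling feature: C2 (bonded to O1) and C1' (the CH carrying CH3 and the C2' methylene) are neighbours. They are the two alkene carbons of a (Z)-but-2-enyl group ortho to the phenolic O1 on the benzene ring.
- Stereochemistry: C2 (S) comes from face selection by a chiral bis(oxazoline)–palladium catalyst. C1' follows from the Z geometry through syn oxypalladation and retentive CO insertion. Both acrylate double bonds are E (Wittig reaction; the coumaroyl unit is used as supplied).

Key step: step 4

Assumption: locants follow benzofuran numbering (O1, C2, C3; side chain C1' = CH(CH3), C2' = CH2O). The (S,S)-ligand is assumed to direct attack to the Si face at C2; if it favours the other face, its mirror image would be used.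

Step 1
Reactants: 1 4-hydroxybenzaldehyde; 2 allyl bromide (3-bromoprop-1-ene)
Product: 3 4-(prop-2-en-1-yloxy)benzaldehyde
Conditions: K2CO3, acetone, reflux
Reagents that add atoms: none
Why: Williamson ether synthesis, in which the phenoxide of the acidic para-formylphenol displaces bromide from the primary allylic halide by SN2.

Step 2
Reactants: 3 4-(prop-2-en-1-yloxy)benzaldehyde
Product: 4 4-hydroxy-3-(prop-2-en-1-yl)benzaldehyde
Conditions: N,N-diethylaniline, 200 °C (sealed tube)
Reagents that add atoms: none
Why: aromatic Claisen rearrangement ([3,3]-sigmatropic shift, then tautomerisation) moves the allyl group to one of the two equivalent ortho positions and frees the phenol.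

Step 3
Reactants: 4 4-hydroxy-3-(prop-2-en-1-yl)benzaldehyde; 5 (Z)-but-2-ene
Product: 6 3-[(2Z)-but-2-en-1-yl]-4-hydroxybenzaldehyde
Conditions: (Z)-but-2-ene (10 equiv), Ru(SIMes)(3,6-Cl2C6H2S2)(=CH-C6H4-2-OiPr) (5 mol%; SIMes = 1,3-dimesitylimidazolidin-2-ylidene), THF, 22 °C
Reagents that add atoms: none
Why: stereoretentive olefin cross-metathesis, in which the dithiolate ruthenium carbene forms all-syn metallacyclobutanes so that the Z geometry of the butene is carried into the product, while excess butene keeps the catalyst as the ethylidene and not the fragile methylidene.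

Step 4
Reactants: 6 3-[(2Z)-but-2-en-1-yl]-4-hydroxybenzaldehyde; 7 carbon monoxide; 8 methanol
Product: 9 methyl (2R)-2-[(2S)-5-formyl-2,3-dihydro-1-benzofuran-2-yl]propanoate
Conditions: Pd(OCOCF3)2 (10 mol%), (S,S)-Bn-BOXAX [2,2'-bis((4S)-4-benzyl-4,5-dihydro-1,3-oxazol-2-yl)-1,1'-binaphthyl] (40 mol%), p-benzoquinone (4 equiv), CO (1 atm), MeOH, rt; then 1 M HCl work-up
Reagents that add atoms: none
Why: Proposed new method: a chloride-free divalent palladium centre held by the C2-symmetric bis(oxazoline) binds the Z-alkene and the phenoxide, which adds syn across it in a 5-exo-trig oxypalladation (O1–C2, ring closure); the secondary C1'–Pd bond then inserts CO with retention and methanolysis of the acylpalladium forms C1'–C2' as the methyl ester, while p-benzoquinone reoxidises zerovalent palladium. The closest known reaction types are the enantioselective domino Wacker cyclisation–methoxycarbonylation of phenols onto 1,1-disubstituted alkenes with this catalyst system and the PdCl2/CuCl2 alkoxycarbonylative cyclisation of alkenols with 1,2-disubstituted alkenes; new here is ligand-controlled syn addition to a 1,2-disubstituted alkene with capture of a secondary alkylpalladium that bears β-hydrogens. C2 is set by the ligand through its choice of alkene face (attack on the Si face at C2 gives 2S), and C1' is fixed relative to C2 by the Z geometry, because syn oxypalladation and retentive insertion place O1 and C2' on the same face of the former double bond. The step needs 5-exo over 6-endo closure, which the one-carbon tether between arene and alkene favours as in Wacker cyclisations of 2-(but-2-enyl)phenols, and CO insertion ahead of β-hydride elimination, which CO saturation of the metal and fast oxypalladation by the acidic para-formylphenol should support. The acidic work-up returns the aldehyde should methanol have masked part of it as an acetal.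

Step 5
Reactants: 9 methyl (2R)-2-[(2S)-5-formyl-2,3-dihydro-1-benzofuran-2-yl]propanoate
Product: 10 tert-butyl (2E)-3-{(2S)-2-[(2R)-1-methoxy-1-oxopropan-2-yl]-2,3-dihydro-1-benzofuran-5-yl}prop-2-enoate
Conditions: Ph3P=CHCO2tBu (1.3 equiv), toluene, 80 °C
Reagents that add atoms: tert-butyl (triphenylphosphoranylidene)acetate, CC(C)(C)OC(=O)C=P(c1ccccc1)(c1ccccc1)c1ccccc1
Why: Wittig olefination with a stabilised ylide gives the E-acrylate, and the ylide is too weak a base to epimerise C1' or to expel the aryloxide by β-elimination.

Step 6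
Reactants: 10 tert-butyl (2E)-3-{(2S)-2-[(2R)-1-methoxy-1-oxopropan-2-yl]-2,3-dihydro-1-benzofuran-5-yl}prop-2-enoate
Product: 11 tert-butyl (2E)-3-{(2S)-2-[(2S)-1-hydroxypropan-2-yl]-2,3-dihydro-1-benzofuran-5-yl}prop-2-enoate
Conditions: LiBH4 (2 equiv), THF, 0 °C → rt; then H2O
Reagents that add atoms: none
Why: chemoselective borohydride reduction, in which the methyl ester (activated by lithium chelation to the β-oxygen O1) should be reduced while the hindered, conjugated tert-butyl ester is spared; no bond at C1' is touched, and its descriptor changes from R to S only through the priority rules.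

Step 7
Reactants: 11 tert-butyl (2E)-3-{(2S)-2-[(2S)-1-hydroxypropan-2-yl]-2,3-dihydro-1-benzofuran-5-yl}prop-2-enoate; 12 p-coumaric acid [(2E)-3-(4-hydroxyphenyl)prop-2-enoic acid]
Product: 13 tert-butyl (2E)-3-[(2S)-2-[(2S)-1-{[(2E)-3-(4-hydroxyphenyl)prop-2-enoyl]oxy}propan-2-yl]-2,3-dihydro-1-benzofuran-5-yl]prop-2-enoate
Conditions: 12 (1.2 equiv), PPh3, DIAD, THF, 0 °C → rt
Reagents that add atoms: none
Why: Mitsunobu esterification, in which the carboxylic acid, far more acidic than the phenol, is the pronucleophile that attacks the alkoxyphosphonium of the primary alcohol, so the phenol needs no protection and, the reacting carbon being CH2, no stereocentre is affected.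

Step 8
Reactants: 13 tert-butyl (2E)-3-[(2S)-2-[(2S)-1-{[(2E)-3-(4-hydroxyphenyl)prop-2-enoyl]oxy}propan-2-yl]-2,3-dihydro-1-benzofuran-5-yl]prop-2-enoate
Product: 14 (2E)-3-[(2S)-2-[(2S)-1-{[(2E)-3-(4-hydroxyphenyl)prop-2-enoyl]oxy}propan-2-yl]-2,3-dihydro-1-benzofuran-5-yl]prop-2-enoic acid
Conditions: TFA–CH2Cl2 (1:4), 0 °C → rt
Reagents that add atoms: none
Why: acidolysis of the tert-butyl ester by alkyl–oxygen cleavage, with loss of 2-methylpropene, should leave the primary cinnamate ester, the aryl alkyl ether and both stereocentres intact at low temperature.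

**Compound list**
1 | 4-hydroxybenzaldehyde | O=Cc1ccc(O)cc1 | starting material
2 | allyl bromide (3-bromoprop-1-ene) | C=CCBr | starting material
3 | 4-(prop-2-en-1-yloxy)benzaldehyde | C=CCOc1ccc(C=O)cc1 | intermediate
4 | 4-hydroxy-3-(prop-2-en-1-yl)benzaldehyde | C=CCc1cc(C=O)ccc1O | intermediate
5 | (Z)-but-2-ene | C/C=C\C | starting material
6 | 3-[(2Z)-but-2-en-1-yl]-4-hydroxybenzaldehyde | C/C=C\Cc1cc(C=O)ccc1O | intermediate
7 | carbon monoxide | [C-]#[O+] | starting material
8 | methanol | CO | starting material
9 | methyl (2R)-2-[(2S)-5-formyl-2,3-dihydro-1-benzofuran-2-yl]propanoate | C[C@@H](C(=O)OC)[C@@H]1Cc2cc(C=O)ccc2O1 | intermediate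
10 | tert-butyl (2E)-3-{(2S)-2-[(2R)-1-methoxy-1-oxopropan-2-yl]-2,3-dihydro-1-benzofuran-5-yl}prop-2-enoate | C[C@@H](C(=O)OC)[C@@H]1Cc2cc(/C=C/C(=O)OC(C)(C)C)ccc2O1 | intermediate
11 | tert-butyl (2E)-3-{(2S)-2-[(2S)-1-hydroxypropan-2-yl]-2,3-dihydro-1-benzofuran-5-yl}prop-2-enoate | C[C@@H](CO)[C@@H]1Cc2cc(/C=C/C(=O)OC(C)(C)C)ccc2O1 | intermediate
12 | p-coumaric acid, (2E)-3-(4-hydroxyphenyl)prop-2-enoic acid | OC(=O)/C=C/c1ccc(O)cc1 | starting material
13 | tert-butyl (2E)-3-[(2S)-2-[(2S)-1-{[(2E)-3-(4-hydroxyphenyl)prop-2-enoyl]oxy}propan-2-yl]-2,3-dihydro-1-benzofuran-5-yl]prop-2-enoate | C[C@@H](COC(=O)/C=C/c1ccc(O)cc1)[C@@H]1Cc2cc(/C=C/C(=O)OC(C)(C)C)ccc2O1 | intermediate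
14 | (2E)-3-[(2S)-2-[(2S)-1-{[(2E)-3-(4-hydroxyphenyl)prop-2-enoyl]oxy}propan-2-yl]-2,3-dihydro-1-benzofuran-5-yl]prop-2-enoic acid | C[C@@H](COC(=O)/C=C/c1ccc(O)cc1)[C@@H]1Cc2cc(/C=C/C(=O)O)ccc2O1 | target

**Step count**
Total steps: 8. Longest linear sequence: 8 steps (1 → 14).

**Steps most likely to fail**

Step 4 (proposed new method). The secondary alkylpalladium may lose a β-hydrogen before it inserts CO. The ligand may discriminate the faces of a 1,2-disubstituted alkene poorly. Closure may also drift toward the 6-endo mode. The fallback uses established chemistry, sets out from 1 and returns at 9. Mitsunobu etherification of 1 with but-3-en-2-ol (PPh3, DIAD, THF) would give racemic 4-(but-3-en-2-yloxy)benzaldehyde F1. Its aromatic Claisen rearrangement (N,N-diethylaniline, 200 °C), through a chair transition state with the methyl group equatorial, should give 3-[(2E)-but-2-en-1-yl]-4-hydroxybenzaldehyde F2. F2 would be cyclised under classical chloride-rich alkoxycarbonylation conditions (PdCl2 cat., CuCl2, NaOAc, CO 1 atm, MeOH, rt; acidic work-up). Under these conditions the phenol attacks the coordinated alkene anti to palladium, and carbonylation of secondary alkylpalladium species is established. Anti addition across the E-alkene leads to the same relative configuration as syn addition across the Z-alkene. The product is racemic methyl (2R*)-2-[(2S*)-5-formyl-2,3-dihydro-1-benzofuran-2-yl]propanoate F3. Separation of the enantiomers by preparative chromatography on a chiral stationary phase would then provide 9, at the cost of half the material.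

Step 3. The Z geometry may erode through secondary metathesis. The double bond may migrate into conjugation with the arene. The free phenol may deactivate the catalyst. The fallback sets out from 4 and returns at 6. Acetalisation of 4 with ethylene glycol (cat. TsOH, toluene, water removal) would give 2-(prop-2-en-1-yl)-4-(1,3-dioxolan-2-yl)phenol F4. Lemieux–Johnson cleavage of the terminal alkene (OsO4 cat., NaIO4, 2,6-lutidine, dioxane–water) gives the arylacetaldehyde, which rests as the lactol 5-(1,3-dioxolan-2-yl)-2,3-dihydro-1-benzofuran-2-ol F5. Salt-free Wittig olefination with ethylidenetriphenylphosphorane (EtPPh3Br, NaN(SiMe3)2, THF, −78 °C → rt, with excess ylide to carry the phenoxide) should give 2-[(2Z)-but-2-en-1-yl]-4-(1,3-dioxolan-2-yl)phenol F6. Mild acid hydrolysis (1 M HCl, THF) then returns 6.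

Step 6. Hydride may also attack the cinnamate (conjugate reduction) or the tert-butyl ester. The aryloxide may be lost by β-elimination from the ester enolate under the basic alkoxyborate medium. The fallback sets out from 9 and returns at 11. Exhaustive reduction of 9 with LiBH4 (THF) would give (2S)-2-[(2S)-5-(hydroxymethyl)-2,3-dihydro-1-benzofuran-2-yl]propan-1-ol F7. Selective oxidation of the benzylic alcohol with activated MnO2 (CH2Cl2, rt) gives (2S)-2-[(2S)-1-hydroxypropan-2-yl]-2,3-dihydro-1-benzofuran-5-carbaldehyde F8. Wittig olefination of F8 with Ph3P=CHCO2tBu (toluene, 80 °C) then gives 11, so that no ester has to be reduced beside the acrylate.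

**Further compounds**
F1 | step 4 | 4-(but-3-en-2-yloxy)benzaldehyde (racemic) | C=CC(C)Oc1ccc(C=O)cc1
F2 | step 4 | 3-[(2E)-but-2-en-1-yl]-4-hydroxybenzaldehyde | C/C=C/Cc1cc(C=O)ccc1O
F3 | step 4 | racemic methyl (2R*)-2-[(2S*)-5-formyl-2,3-dihydro-1-benzofuran-2-yl]propanoate (9 and its enantiomer, 1:1) | C[C@@H](C(=O)OC)[C@@H]1Cc2cc(C=O)ccc2O1.C[C@H](C(=O)OC)[C@H]1Cc2cc(C=O)ccc2O1
F4 | step 3 | 2-(prop-2-en-1-yl)-4-(1,3-dioxolan-2-yl)phenol | C=CCc1cc(C2OCCO2)ccc1O
F5 | step 3 | 5-(1,3-dioxolan-2-yl)-2,3-dihydro-1-benzofuran-2-ol (racemic lactol) | OC1Cc2cc(C3OCCO3)ccc2O1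
F6 | step 3 | 2-[(2Z)-but-2-en-1-yl]-4-(1,3-dioxolan-2-yl)phenol | C/C=C\Cc1cc(C2OCCO2)ccc1O
F7 | step 6 | (2S)-2-[(2S)-5-(hydroxymethyl)-2,3-dihydro-1-benzofuran-2-yl]propan-1-ol | C[C@@H](CO)[C@@H]1Cc2cc(CO)ccc2O1
F8 | step 6 | (2S)-2-[(2S)-1-hydroxypropan-2-yl]-2,3-dihydro-1-benzofuran-5-carbaldehyde | C[C@@H](CO)[C@@H]1Cc2cc(C=O)ccc2O1
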